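Alpha, with 2 equiv of second end groups, holds 16.3% links on its flat stretch, while gamma, with 0.50 equiv, holds 5.97%, so the second end groups set what each flask's ledger pays into links.

| flask | first end groups | second end groups | remark | time |
|---|---|---|---|---|
| eta | 0.30 M | 1 equiv | run made earlier |  |
| gamma | 0.30 M | 0.50 equiv | run made earlier |  |
| alpha | 0.30 M | 2 equiv | run made earlier |  |
| winter | 0.30 M (fed, over 5.0 min) | 1.00 equiv | all else is in the flask from the start; the feed brings no volume worth counting | 6.0 min |
| summer | 0.30 M | 1.00 equiv (fed, over 5.0 min) | all else is in the flask from the start; the feed brings no volume worth counting | 6.0 min |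
| noon | 0.30 M | 1.00 equiv (in portions, 3, over 5.0 min) | first portion at the start, last at 5.0 min | 6.0 min |
| spring | 0.30 M | 1.00 equiv | everything together at the start | 6.0 min |

| run | time / min | links / % |
|---|---|---|
| eta | 0.500 | 10.9 |
| eta | 1.00 | 10.6 |
| eta | 1.50 | 11.1 |
| eta | 2.00 | 9.7 |
| eta | 2.50 | 9.2 |
| eta | 3.00 | 9.2 |
| eta | 4.00 | 9.6 |
| gamma | 0.250 | 4.2 |
| gamma | 0.667 | 5.1 |
| gamma | 1.33 | 4.8 |
| gamma | 2.00 | 7.7 |
| gamma | 3.00 | 6.2 |
| gamma | 4.00 | 7.4 |
| gamma | 5.00 | 6.4 |
| alpha | 0.667 | 18.3 |
| alpha | 1.33 | 17.0 |
| alpha | 2.00 | 16.6 |
| alpha | 3.00 | 15.5 |
| alpha | 4.00 | 13.1 |
| alpha | 5.00 | 17.3 |

(standard deviation of a reading: 1 percentage point)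



- which flask leads in amount of links, in percent of the first end groups charged ("all alike" within 1.5 percentage points) (winter / summer / noon / spring / all alike)
- how much links is there at the end, in percent of the first end groups charged: winter
- how much links is there at the end, in percent of the first end groups charged: summer
- how much links is there at the end, in percent of the first end groups charged: noon
- how much links is there at the end, in percent of the first end groups charged: spring

I try one reading of the flat stretches: that the ledger of first end groups has closed on them, whatever balance may stand beside it. I keep the ledger in first end groups, the limiting reagent, and assume that an unseen loss takes them in pairs. Each small sum of first end groups then splits between links and the loss. The loss grows with the square of the concentration, so links get a share equal to the level over the level plus the standing concentration. Adding up these entries as the concentration falls from the charge A gives a links share of b/A times the natural log of 1 plus A/b, where b is the level.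

Eta stands at 10.0%, and that gives a break-even level of 0.00837 M, the concentration of first end groups at which links and the loss run equally at 1 equiv. I take the level to be proportional to the second end groups present. It then returns 5.98% for gamma and 16.4% for alpha, close to their readings.

Now the flasks. Spring repeats eta, so I enter 10.0%. Noon's first portion meets the charge at a third of the level, which gives 4.36%, and I enter nothing for its later portions. The plateau stands by 0.500 min, shorter than the feed, so the feed lasts 10.0 spending times. Summer's second end groups come in slowly, so as a rough guess I cut the level by that count, which gives 1.64%; the figure is an estimate, not a tally of when links form. In winter the same count keeps the standing first end groups far below the charge, so I put winter first, above spring, without a firm figure.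

The forecast has winter 10%, summer 10%, noon 10%, spring 10%, all alike: “The addition history is therefore forgotten”.

The flasks give winter 23.9%, spring 10.1%, noon 4.63% and summer 1.91%, so winter leads.

    first end groups + second end groups → links (k = 0.0895 L mol⁻¹ s⁻¹)
    links ⇌ isomer of the product (K = 0.954, k = 0.0222 s⁻¹)
    2 first end groups → homo dimer (k = 0.555 L mol⁻¹ s⁻¹)

At 0.0465 min in summer, the step to homo dimer uses first end groups 710 times as fast as the step to links. By 3.00 min my level, scaled to the second end groups standing, is 0.00476 M, above the 0.00182 M of first end groups, but these are 0.608% of the charge, and summer's links stand at 1.74%.

The readings were generated by integration with made-up constants, noise included.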